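The octaprenyl chain is disconnected at the sp2–sp3 bond between the vinylic CH of the seventh trisubstituted alkene (counted from the isopropylidene terminus) and the allylic CH2 next to it. Because this CH2 is homoallylic to the C(CH3)=CH alkene nearest the chroman, it can arise as the terminal carbon of an (E)-1,3-diene. In one flask, 9-BBN hydroboration of that diene and B-alkyl Suzuki–Miyaura coupling with a C34 (E)-alkenyl iodide form the bond and complete the skeleton with all alkene geometries retained. The iodide stems from two farnesyl units and a syn-carboalumination; the pyran ring of the chroman, with C2 taken from (R)-linalool, is closed by Pd-catalysed C–O coupling.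

Key step: step 16

Assumption: commercial (R)-(−)-linalool of high enantiomeric purity fixes C2 of the chroman; the sulfone-bearing carbon of 6–8 is formed as a mixture of epimers and is removed in step 5.

**Route**

Step 1
Reactants: 1 (2E,6E)-farnesyl bromide
Product: 2 (2E,6E)-farnesyl p-tolyl sulfone
Conditions: TolSO2Na, DMF, rt
Reagents that add atoms: sodium p-toluenesulfinate, Cc1ccc(cc1)S(=O)[O-].[Na+]
Why: SN2 S-alkylation of the sulfinate by the primary allylic bromide (allylic sulfone synthesis) should leave both (E)-alkenes untouched.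

Step 2
Reactants: 3 (2E,6E)-farnesyl acetate
Product: 4 (2E,6E,10E)-12-hydroxyfarnesyl acetate
Conditions: SeO2 (cat.), t-BuOOH, salicylic acid (cat.), CH2Cl2, 0 °C to rt
Reagents that add atoms: tert-butyl hydroperoxide, CC(C)(C)OO (oxygen atom, relayed through catalytic SeO2)
Why: Riley-type allylic oxidation (ene reaction, then [2,3]-sigmatropic shift) should select the (E)-methyl group of the terminal, most electron-rich isopropylidene unit and give the (E)-allylic alcohol.

Step 3
Reactants: 4 (2E,6E,10E)-12-hydroxyfarnesyl acetate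
Product: 5 (2E,6E,10E)-12-bromofarnesyl acetate
Conditions: CBr4, PPh3, CH2Cl2, 0 °C
Reagents that add atoms: carbon tetrabromide, BrC(Br)(Br)Br
Why: Appel bromination should convert the primary allylic alcohol into the bromide under neutral conditions without allylic transposition or loss of the acetate.

Step 4
Reactants: 2 (2E,6E)-farnesyl p-tolyl sulfone; 5 (2E,6E,10E)-12-bromofarnesyl acetate
Product: 7 (2E,6E,10E,14E,18E)-3,7,11,15,19,23-hexamethyl-13-(p-tolylsulfonyl)tetracosa-2,6,10,14,18,22-hexaen-1-yl acetate, via lithiated sulfone 6 (not isolated)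
Conditions: n-BuLi, THF/DMPU, −78 °C; then 5, −78 to −20 °C
Reagents that add atoms: none
Why: sulfone-anion allylation (Julia/Biellmann-type coupling) — the α-sulfonyl carbanion should displace the allylic bromide by SN2 much faster than it attacks the acetate at −78 °C, and the new stereocentre at the sulfone carbon is of no consequence.

Step 5
Reactants: 7 C30 sulfone acetate
Product: 9 all-(E)-hexaprenol, via hydroxy sulfone 8 (not isolated)
Conditions: LiBHEt3 (excess), THF, 0 °C; then Pd(dppp)Cl2 (cat.), 0 °C to rt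
Reagents that add atoms: none
Why: LiBHEt3 should first cleave the acetate to the alkoxide, after which zerovalent palladium ionises the allylic sulfone and hydride is delivered to the less substituted allyl terminus (Pd-catalysed reductive desulfonylation), keeping the trisubstituted (E)-alkene in place.

Step 6
Reactants: 9 all-(E)-hexaprenol
Product: 10 all-(E)-hexaprenyl bromide
Conditions: PBr3, Et2O, 0 °C
Reagents that add atoms: phosphorus tribromide, BrP(Br)Br
Why: bromination of the primary allylic alcohol with PBr3 should proceed by SN2 displacement at 0 °C with the (2E) geometry retained.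

Step 7
Reactants: 10 all-(E)-hexaprenyl bromide
Product: 11 (5E,9E,13E,17E,21E)-6,10,14,18,22,26-hexamethylheptacosa-5,9,13,17,21,25-hexaen-1-yne
Conditions: propyne, n-BuLi (2 equiv per propyne), TMEDA, Et2O/hexane, −78 to 0 °C; then 10, THF, −78 °C to rt; aq. NH4Cl
Reagents that add atoms: propyne, CC#C
Why: propargylation with 1,3-dilithiopropyne — its sp3 carbanion terminus is the more nucleophilic site and should alkylate the allylic bromide by SN2, so that protonation gives the terminal alkyne directly.

Step 8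
Reactants: 11 C33 terminal alkyne
Product: 13 (1E,5E,9E,13E,17E,21E)-1-iodo-2,6,10,14,18,22,26-heptamethylheptacosa-1,5,9,13,17,21,25-heptaene, via alkenyldimethylalane 12 (not isolated)
Conditions: Me3Al, Cp2ZrCl2 (cat.), CH2Cl2, 0 °C to rt; then I2, THF, −30 to 0 °C
Reagents that add atoms: trimethylaluminium, C[Al](C)C; iodine, II
Why: Negishi zirconium-catalysed carboalumination adds CH3 and Al syn across the terminal alkyne with Al on the terminal carbon, and iodinolysis of the C–Al bond with retention should fix the (E)-2-methyl-1-iodoalkene.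

Step 9
Reactants: 14 2,3-dimethylphenol
Product: 15 (2,3-dimethylphenoxy)triisopropylsilane
Conditions: i-Pr3SiCl, imidazole, DMF, rt
Reagents that add atoms: triisopropylsilyl chloride, CC(C)[Si](Cl)(C(C)C)C(C)C
Why: imidazole-promoted O-silylation installs an ether that should withstand bases, boranes and organometallic reagents and is removed by fluoride at the end.

Step 10
Reactants: 15 (2,3-dimethylphenoxy)triisopropylsilane
Product: 17 (5-iodo-2,3-dimethylphenoxy)triisopropylsilane, via arylboronate 16 (not isolated)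
Conditions: [Ir(OMe)(cod)]2 (cat.), dtbpy, B2pin2, THF, 80 °C; evaporate; then CuI (cat.), 1,10-phenanthroline, KI, MeOH/H2O, air, 80 °C
Reagents that add atoms: potassium iodide, [K+].[I-]
Why: iridium-catalysed C–H borylation is sterically controlled and should take the only ring C–H flanked by two hydrogens (C5), and copper-mediated iododeboronation then replaces boron by iodine at the same carbon.

Step 11
Reactants: 17 (5-iodo-2,3-dimethylphenoxy)triisopropylsilane
Product: 18 (4-bromo-5-iodo-2,3-dimethylphenoxy)triisopropylsilane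
Conditions: NBS, MeCN, 0 °C to rt, dark
Reagents that add atoms: N-bromosuccinimide, O=C1CCC(=O)N1Br
Why: electrophilic aromatic bromination should occur para to the silyloxy group (C4), the free ortho position being shielded by the triisopropylsilyl group.

Step 12
Reactants: 19 (R)-(−)-linalool; 18 (4-bromo-5-iodo-2,3-dimethylphenoxy)triisopropylsilane
Product: 21 (R)-1-(2-bromo-3,4-dimethyl-5-triisopropylsilyloxyphenyl)-3,7-dimethyloct-6-en-3-ol, via alkylborane 20 (not isolated)
Conditions: 19, 9-BBN (1.5 equiv), THF, 0 °C to rt; then 18, Pd(dppf)Cl2·CH2Cl2 (cat.), aq. K3PO4, DMF, rt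
Reagents that add atoms: none
Why: 9-BBN hydroborates the monosubstituted vinyl group anti-Markovnikov in preference to the trisubstituted alkene and the hindered tertiary hydroxyl, and B-alkyl Suzuki–Miyaura coupling at room temperature should engage the C–I bond only, leaving C–Br and the carbinol stereocentre untouched.

Step 13
Reactants: 21 (R)-bromoaryl carbinol
Product: 22 (R)-triisopropyl{[2,7,8-trimethyl-2-(4-methylpent-3-en-1-yl)chroman-6-yl]oxy}silane
Conditions: Pd(OAc)2 (cat.), 2-(di-tert-butylphosphino)-1,1'-binaphthyl, Cs2CO3, toluene, 80 °C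
Reagents that add atoms: none
Why: intramolecular Pd-catalysed C–O coupling (Buchwald–Hartwig-type etherification) closes the pyran ring at the aryl carbon, so the C–O bond of the tertiary carbinol is never broken and the (R) configuration is retained at C2; a tertiary alkoxide also offers no hydrogen for β-hydride elimination.

Step 14
Reactants: 22 (R)-chroman with 4-methylpent-3-enyl side chain
Product: 23 (R,E)-2-methyl-5-[2,7,8-trimethyl-6-(triisopropylsilyloxy)chroman-2-yl]pent-2-enal
Conditions: methacrolein (excess), second-generation Hoveyda–Grubbs catalyst RuCl2(H2IMes)(=CH–C6H4-2-O-i-Pr) (cat.), CH2Cl2, 40 °C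
Reagents that add atoms: methacrolein, C=C(C)C=O
Why: olefin cross-metathesis exchanges the isopropylidene terminus for the methacrolein-derived unit with loss of isobutene, and the conjugated trisubstituted enal should form as the thermodynamically favoured (E) isomer.

Step 15
Reactants: 23 (R,E)-enal
Product: 24 (R)-triisopropyl({2,7,8-trimethyl-2-[(3E)-4-methylhexa-3,5-dien-1-yl]chroman-6-yl}oxy)silane
Conditions: Ph3PCH3Br, KN(SiMe3)2, THF, 0 °C; then 23, −78 to 0 °C
Reagents that add atoms: methyltriphenylphosphonium bromide, C[P+](c1ccccc1)(c1ccccc1)c1ccccc1.[Br-]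
Why: Wittig methylenation of the aldehyde should give the terminal vinyl group without affecting the trisubstituted (E)-alkene.

Step 16
Reactants: 24 (R,E)-diene; 13 C34 (E)-alkenyl iodide
Product: 26 O-triisopropylsilyl plastochromanol 8, via homoallylic alkylborane 25 (not isolated)
Conditions: 24 (1.2 equiv), 9-BBN (1.2 equiv), THF, 0 °C to rt; then 13, Pd(dppf)Cl2·CH2Cl2 (cat.), AsPh3, aq. Cs2CO3, DMF/THF, rt, degassed, dark
Reagents that add atoms: none
Why: 9-BBN adds syn and anti-Markovnikov to the terminal CH=CH2 of the diene to give the primary homoallylic borane 25; zerovalent palladium inserts into the C–I bond of 13, the base-activated borate transfers its primary alkyl group to palladium, and reductive elimination forms the vinylic CH–allylic CH2 bond. The closest known reaction type is the B-alkyl Suzuki–Miyaura coupling of a 9-BBN-derived primary alkylborane with an alkenyl iodide, here fed by the established terminal hydroboration of an (E)-4-methyl-1,3-diene. No ring is closed and no stereocentre is created; the (E) geometry of the junction alkene is inherited from 13 because oxidative addition and reductive elimination are stereoretentive, while the (E)-alkene of 24 and C2 are spectators. The step needs hydroboration at the monosubstituted diene terminus only, which the bulk of 9-BBN secures, and 13 with its seven alkenes is added only after the borane has been consumed. It also needs transfer of the primary alkyl group rather than the secondary bicyclic B–C bonds, which is intrinsic to B-alkyl-9-BBN reagents, and the wide-bite-angle dppf ligand should favour reductive elimination over β-hydride elimination.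

Step 17
Reactants: 26 O-triisopropylsilyl plastochromanol 8
Product: 27 plastochromanol 8
Conditions: Bu4NF, AcOH, THF, 0 °C to rt, argon
Reagents that add atoms: none
Why: fluoride-mediated cleavage of the aryl silyl ether (desilylation) should free the phenol, with acetic acid keeping the oxidation-prone chromanol protonated.

**Compound list**

1 | (2E,6E)-farnesyl bromide | CC(C)=CCC/C(C)=C/CC/C(C)=C/CBr | starting material
2 | (2E,6E)-farnesyl p-tolyl sulfone | CC(C)=CCC/C(C)=C/CC/C(C)=C/CS(=O)(=O)c1ccc(C)cc1 | intermediate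
3 | (2E,6E)-farnesyl acetate | CC(C)=CCC/C(C)=C/CC/C(C)=C/COC(C)=O | starting material
4 | (2E,6E,10E)-12-hydroxy-3,7,11-trimethyldodeca-2,6,10-trien-1-yl acetate | OC/C(C)=C/CC/C(C)=C/CC/C(C)=C/COC(C)=O | intermediate
5 | (2E,6E,10E)-12-bromo-3,7,11-trimethyldodeca-2,6,10-trien-1-yl acetate | BrC/C(C)=C/CC/C(C)=C/CC/C(C)=C/COC(C)=O | intermediate
6 | α-lithiated farnesyl p-tolyl sulfone (not isolated) | CC(C)=CCC/C(C)=C/CC/C(C)=C/C([Li])S(=O)(=O)c1ccc(C)cc1 | intermediate
7 | (2E,6E,10E,14E,18E)-3,7,11,15,19,23-hexamethyl-13-(p-tolylsulfonyl)tetracosa-2,6,10,14,18,22-hexaen-1-yl acetate (epimers at C13) | CC(C)=CCC/C(C)=C/CC/C(C)=C/C(C/C(C)=C/CC/C(C)=C/CC/C(C)=C/COC(C)=O)S(=O)(=O)c1ccc(C)cc1 | intermediate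
8 | corresponding C30 hydroxy sulfone, present as its lithium alkoxide (not isolated) | CC(C)=CCC/C(C)=C/CC/C(C)=C/C(C/C(C)=C/CC/C(C)=C/CC/C(C)=C/CO)S(=O)(=O)c1ccc(C)cc1 | intermediate
9 | all-(E)-hexaprenol, (2E,6E,10E,14E,18E)-3,7,11,15,19,23-hexamethyltetracosa-2,6,10,14,18,22-hexaen-1-ol | CC(C)=CCC/C(C)=C/CC/C(C)=C/CC/C(C)=C/CC/C(C)=C/CC/C(C)=C/CO | intermediate
10 | all-(E)-hexaprenyl bromide | CC(C)=CCC/C(C)=C/CC/C(C)=C/CC/C(C)=C/CC/C(C)=C/CC/C(C)=C/CBr | intermediate
11 | (5E,9E,13E,17E,21E)-6,10,14,18,22,26-hexamethylheptacosa-5,9,13,17,21,25-hexaen-1-yne | CC(C)=CCC/C(C)=C/CC/C(C)=C/CC/C(C)=C/CC/C(C)=C/CC/C(C)=C/CCC#C | intermediate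
12 | (E)-alkenyldimethylalane from syn-methylalumination of 11 (not isolated) | CC(C)=CCC/C(C)=C/CC/C(C)=C/CC/C(C)=C/CC/C(C)=C/CC/C(C)=C/CC/C(C)=C/[Al](C)C | intermediate
13 | (1E,5E,9E,13E,17E,21E)-1-iodo-2,6,10,14,18,22,26-heptamethylheptacosa-1,5,9,13,17,21,25-heptaene | CC(C)=CCC/C(C)=C/CC/C(C)=C/CC/C(C)=C/CC/C(C)=C/CC/C(C)=C/CC/C(C)=C/I | intermediate
14 | 2,3-dimethylphenol | Cc1cccc(O)c1C | starting material
15 | (2,3-dimethylphenoxy)triisopropylsilane | Cc1cccc(O[Si](C(C)C)(C(C)C)C(C)C)c1C | intermediate
16 | 2-[3,4-dimethyl-5-(triisopropylsilyloxy)phenyl]-4,4,5,5-tetramethyl-1,3,2-dioxaborolane (not isolated) | Cc1cc(B2OC(C)(C)C(C)(C)O2)cc(O[Si](C(C)C)(C(C)C)C(C)C)c1C | intermediate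
17 | (5-iodo-2,3-dimethylphenoxy)triisopropylsilane | Cc1cc(I)cc(O[Si](C(C)C)(C(C)C)C(C)C)c1C | intermediate
18 | (4-bromo-5-iodo-2,3-dimethylphenoxy)triisopropylsilane | Cc1c(Br)c(I)cc(O[Si](C(C)C)(C(C)C)C(C)C)c1C | intermediate
19 | (R)-(−)-linalool | CC(C)=CCC[C@@](C)(O)C=C | starting material
20 | (S)-1-(9-borabicyclo[3.3.1]nonan-9-yl)-3,7-dimethyloct-6-en-3-ol (not isolated) | CC(C)=CCC[C@@](C)(O)CCB1C2CCCC1CCC2 | intermediate
21 | (R)-1-[2-bromo-3,4-dimethyl-5-(triisopropylsilyloxy)phenyl]-3,7-dimethyloct-6-en-3-ol | CC(C)=CCC[C@@](C)(O)CCc1cc(O[Si](C(C)C)(C(C)C)C(C)C)c(C)c(C)c1Br | intermediate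
22 | (R)-triisopropyl{[2,7,8-trimethyl-2-(4-methylpent-3-en-1-yl)chroman-6-yl]oxy}silane | CC(C)=CCC[C@]1(C)CCc2cc(O[Si](C(C)C)(C(C)C)C(C)C)c(C)c(C)c2O1 | intermediate
23 | (R,E)-2-methyl-5-[2,7,8-trimethyl-6-(triisopropylsilyloxy)chroman-2-yl]pent-2-enal | O=C/C(C)=C/CC[C@]1(C)CCc2cc(O[Si](C(C)C)(C(C)C)C(C)C)c(C)c(C)c2O1 | intermediate
24 | (R)-triisopropyl({2,7,8-trimethyl-2-[(3E)-4-methylhexa-3,5-dien-1-yl]chroman-6-yl}oxy)silane | C=C/C(C)=C/CC[C@]1(C)CCc2cc(O[Si](C(C)C)(C(C)C)C(C)C)c(C)c(C)c2O1 | intermediate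
25 | 9-{(3E)-3-methyl-6-[(2R)-2,7,8-trimethyl-6-(triisopropylsilyloxy)chroman-2-yl]hex-3-en-1-yl}-9-borabicyclo[3.3.1]nonane (not isolated) | C(C/C(C)=C/CC[C@]1(C)CCc2cc(O[Si](C(C)C)(C(C)C)C(C)C)c(C)c(C)c2O1)B1C2CCCC1CCC2 | intermediate
26 | (2R)-O-triisopropylsilyl plastochromanol 8 | CC(C)=CCC/C(C)=C/CC/C(C)=C/CC/C(C)=C/CC/C(C)=C/CC/C(C)=C/CC/C(C)=C/CC/C(C)=C/CC[C@]1(C)CCc2cc(O[Si](C(C)C)(C(C)C)C(C)C)c(C)c(C)c2O1 | intermediate
27 | plastochromanol 8, (2R) | CC(C)=CCC/C(C)=C/CC/C(C)=C/CC/C(C)=C/CC/C(C)=C/CC/C(C)=C/CC/C(C)=C/CC/C(C)=C/CC[C@]1(C)CCc2cc(O)c(C)c(C)c2O1 | target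

**Step count and risks**

Total steps: 17. Longest linear sequence: 9 steps (3 to 27 through steps 2–8, 16 and 17; the chroman branch 14 to 27 through steps 9–17 is equally long).

Steps most likely to fail:

1. Step 16 (key step). Hydroboration of the conjugated diene may not be clean (boron placed at the allylic position, or a second hydroboration). Transmetalation of the bulky, very lipophilic alkylborane may also be slow relative to protodeboronation or β-hydride elimination. The fallback is a Negishi alkyl–alkenyl coupling, setting out from 24 and returning to the route at 26. Diene 24 is hydroborated with 9-BBN to 25 and oxidised (NaOH, H2O2) to the homoallylic alcohol (R,E)-3-methyl-6-[2,7,8-trimethyl-6-(triisopropylsilyloxy)chroman-2-yl]hex-3-en-1-ol F1, which can be freed from regioisomers by chromatography. I2/PPh3/imidazole should give the primary iodide F2, and t-BuLi (2 equiv, Et2O, −78 °C) the alkyllithium F3. ZnBr2 then gives the alkylzinc bromide F4, and Pd(dppf)Cl2-catalysed coupling of F4 with 13 (THF, rt) should give 26.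

2. Step 13. Oxidative addition into the electron-rich, doubly ortho-substituted C–Br bond may be slow, so that reductive loss of bromine or dehydration of the tertiary carbinol competes. The fallback forms the C2–O bond first by asymmetric allylic etherification and closes the pyran ring at C4–C4a by intramolecular B-alkyl Suzuki–Miyaura coupling. It sets out from 15 and returns at 22, and (R)-linalool 19 is then not needed. para-Bromination of 15 (NBS, MeCN) gives (4-bromo-2,3-dimethylphenoxy)triisopropylsilane F5. Bromine–lithium exchange (n-BuLi, THF, −78 °C) gives the aryllithium F6, B(OMe)3 the dimethyl arylboronate F7, and H2O2/NaHCO3 oxidation 2,3-dimethyl-4-(triisopropylsilyloxy)phenol F8. ortho-Bromination (NBS, i-Pr2NH cat., CH2Cl2) gives 6-bromo-2,3-dimethyl-4-(triisopropylsilyloxy)phenol F9. Tsuji–Trost asymmetric O-allylation with geranyl methyl carbonate (Pd2(dba)3·CHCl3, enantiopure N,N'-(cyclohexane-1,2-diyl)bis[2-(diphenylphosphino)benzamide], CH2Cl2), with the ligand enantiomer chosen for the (R) product, should give the branched tertiary aryl ether F10. 9-BBN hydroboration of its vinyl group gives the alkylborane F11, which under Pd(dppf)Cl2/aq. K3PO4 at high dilution should close the pyran ring to 22.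

3. Step 14. The trisubstituted alkene may enter the metathesis cycle too slowly, so that catalyst decomposition and self-metathesis of methacrolein limit conversion. The fallback is allylic C–H oxidation, setting out from 22 and returning at 23. SeO2 (cat.)/t-BuOOH should oxidise the (E)-methyl group of the isopropylidene terminus to the (E)-allylic alcohol (R,E)-2-methyl-5-[2,7,8-trimethyl-6-(triisopropylsilyloxy)chroman-2-yl]pent-2-en-1-ol F12, and MnO2 (CH2Cl2) then oxidises F12 to enal 23.

**Further compounds**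

F1 | step 16 | (R,E)-3-methyl-6-[2,7,8-trimethyl-6-(triisopropylsilyloxy)chroman-2-yl]hex-3-en-1-ol | OCC/C(C)=C/CC[C@]1(C)CCc2cc(O[Si](C(C)C)(C(C)C)C(C)C)c(C)c(C)c2O1
F2 | step 16 | (R)-{[2-((3E)-6-iodo-4-methylhex-3-en-1-yl)-2,7,8-trimethylchroman-6-yl]oxy}triisopropylsilane | ICC/C(C)=C/CC[C@]1(C)CCc2cc(O[Si](C(C)C)(C(C)C)C(C)C)c(C)c(C)c2O1
F3 | step 16 | homoallylic alkyllithium from F2 | [Li]CC/C(C)=C/CC[C@]1(C)CCc2cc(O[Si](C(C)C)(C(C)C)C(C)C)c(C)c(C)c2O1
F4 | step 16 | homoallylic alkylzinc bromide from F3 | Br[Zn]CC/C(C)=C/CC[C@]1(C)CCc2cc(O[Si](C(C)C)(C(C)C)C(C)C)c(C)c(C)c2O1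
F5 | step 13 | (4-bromo-2,3-dimethylphenoxy)triisopropylsilane | Cc1c(Br)ccc(O[Si](C(C)C)(C(C)C)C(C)C)c1C
F6 | step 13 | [2,3-dimethyl-4-(triisopropylsilyloxy)phenyl]lithium | Cc1c([Li])ccc(O[Si](C(C)C)(C(C)C)C(C)C)c1C
F7 | step 13 | dimethyl [2,3-dimethyl-4-(triisopropylsilyloxy)phenyl]boronate | COB(OC)c1ccc(O[Si](C(C)C)(C(C)C)C(C)C)c(C)c1C
F8 | step 13 | 2,3-dimethyl-4-(triisopropylsilyloxy)phenol | Cc1c(O)ccc(O[Si](C(C)C)(C(C)C)C(C)C)c1C
F9 | step 13 | 6-bromo-2,3-dimethyl-4-(triisopropylsilyloxy)phenol | Cc1c(O)c(Br)cc(O[Si](C(C)C)(C(C)C)C(C)C)c1C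
F10 | step 13 | (R)-{5-bromo-4-[(3,7-dimethylocta-1,6-dien-3-yl)oxy]-2,3-dimethylphenoxy}triisopropylsilane | C=C[C@@](C)(CCC=C(C)C)Oc1c(Br)cc(O[Si](C(C)C)(C(C)C)C(C)C)c(C)c1C
F11 | step 13 | 9-BBN adduct at the vinyl group of F10 | C(C[C@@](C)(CCC=C(C)C)Oc1c(Br)cc(O[Si](C(C)C)(C(C)C)C(C)C)c(C)c1C)B1C2CCCC1CCC2
F12 | step 14 | (R,E)-2-methyl-5-[2,7,8-trimethyl-6-(triisopropylsilyloxy)chroman-2-yl]pent-2-en-1-ol | OC/C(C)=C/CC[C@]1(C)CCc2cc(O[Si](C(C)C)(C(C)C)C(C)C)c(C)c(C)c2O1
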